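**Plan**

- Retrosynthesis: the two O–Si bonds are cut first, then the C2–C3 bond of the pyranone ring (back to an aryl diazomethyl ketone), then the acyl–CHN2 bond, the O1–C2 aryl ether bond and last the C3–C4 bond of the heptan-2-ol chain.
- Enabling feature: in the open precursor C2 carries O1 and one hydrogen and lies six atoms from C3, the carbon α to the C4 aryl ketone on the benzene ring. A C3 ketocarbenoid can therefore insert into the C2–H bond of a sec-alkyl aryl ether and close the only new ring.
- Forward: a C5 Grignard reagent opens (S)-propylene oxide; the resulting alcohol is joined to a monosilylated bromohydroquinone aldehyde by Mitsunobu etherification; the aldehyde is taken to the acid and the diazo ketone; the pyranone ring closes onto the bought benzene ring; both silyl ethers are removed.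
- Stereochemistry: the single stereocentre comes from (S)-propylene oxide, is inverted once in the Mitsunobu step to the (R) ether, and is carried with retention into the (R) quaternary C2 by the C–H insertion.

Key step: step 8

Remark: C2 of the target is (R); since C3 takes the place of the methine hydrogen with retention, the (R) ether 12 maps onto (R)-13 with the same descriptor.

**Step 1**
Reactants: 1 4-bromo-2,5-dimethoxybenzaldehyde
Product: 2 4-bromo-2,5-dihydroxybenzaldehyde
Conditions: BBr3, CH2Cl2, −78 °C to rt; H2O
Reagents that add atoms: none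
Why: Lewis acid ether cleavage, in which BBr3 complexes each aryl methyl ether oxygen and bromide removes the methyl group by SN2, is the standard aryl methyl ether demethylation and should leave the aldehyde and the aryl bromide intact after aqueous work-up.

**Step 2**
Reactants: 2 4-bromo-2,5-dihydroxybenzaldehyde
Product: 3 4-bromo-5-(tert-butyldimethylsilyloxy)-2-hydroxybenzaldehyde
Conditions: TBSCl (1.05 equiv), imidazole, CH2Cl2, 0 °C
Reagents that add atoms: tert-butyldimethylsilyl chloride, CC(C)(C)[Si](C)(C)Cl
Why: Regioselective phenol silylation should occur at the free 5-hydroxyl because the 2-hydroxyl is held in an intramolecular hydrogen bond to the aldehyde and is the poorer nucleophile, as is usual for 2,5-dihydroxybenzaldehydes.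

**Step 3**
Reactants: 4 4-bromo-2-methylbutan-2-ol
Product: 5 [(4-bromo-2-methylbutan-2-yl)oxy]triethylsilane
Conditions: TESOTf, 2,6-lutidine, CH2Cl2, 0 °C
Reagents that add atoms: triethylsilyl trifluoromethanesulfonate, CC[Si](CC)(CC)OS(=O)(=O)C(F)(F)F
Why: Silyl triflate silylation under 2,6-lutidine buffering is the standard way to cap a hindered tertiary alcohol and should not disturb the primary bromide.

**Step 4**
Reactants: 5 [(4-bromo-2-methylbutan-2-yl)oxy]triethylsilane; 6 (S)-2-methyloxirane ((S)-propylene oxide)
Product: 8 (2S)-6-methyl-6-(triethylsilyloxy)heptan-2-ol, via alkylmagnesium bromide 7 (not isolated)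
Conditions: Mg, THF, 40 °C; then CuI (10 mol%), 6, THF, −30 to 0 °C; aqueous work-up
Reagents that add atoms: none
Why: Grignard formation followed by copper-catalysed SN2 opening of a terminal epoxide at its unsubstituted carbon leaves the stereocentre of 6 untouched, so the (S) configuration of the epoxide is carried unchanged into the secondary alcohol.

**Step 5**
Reactants: 3 4-bromo-5-(tert-butyldimethylsilyloxy)-2-hydroxybenzaldehyde; 8 (2S)-6-methyl-6-(triethylsilyloxy)heptan-2-ol
Product: 9 4-bromo-5-(tert-butyldimethylsilyloxy)-2-{[(2R)-6-methyl-6-(triethylsilyloxy)heptan-2-yl]oxy}benzaldehyde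
Conditions: PPh3, DIAD, THF, 0 °C to rt
Reagents that add atoms: none
Why: In this Mitsunobu etherification the salicylaldehyde-type phenol is acidic enough to protonate the betaine and its phenoxide displaces the alkoxyphosphonium ion by SN2 with inversion, turning the (S) carbinol into the (R) aryl ether while the tertiary silyl ether stays inert.

**Step 6**
Reactants: 9 4-bromo-5-(tert-butyldimethylsilyloxy)-2-{[(2R)-6-methyl-6-(triethylsilyloxy)heptan-2-yl]oxy}benzaldehyde
Product: 10 4-bromo-5-(tert-butyldimethylsilyloxy)-2-{[(2R)-6-methyl-6-(triethylsilyloxy)heptan-2-yl]oxy}benzoic acid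
Conditions: NaClO2, NaH2PO4, 2-methylbut-2-ene, t-BuOH/H2O, rt
Reagents that add atoms: sodium chlorite, [Na+].[O-]Cl=O
Why: The Pinnick oxidation converts the aldehyde to the acid with chlorous acid near pH 4 while 2-methylbut-2-ene traps hypochlorous acid, conditions under which both silyl ethers, the aryl bromide and the ether stereocentre should be inert.

**Step 7**
Reactants: 10 4-bromo-5-(tert-butyldimethylsilyloxy)-2-{[(2R)-6-methyl-6-(triethylsilyloxy)heptan-2-yl]oxy}benzoic acid
Product: 12 1-[4-bromo-5-(tert-butyldimethylsilyloxy)-2-{[(2R)-6-methyl-6-(triethylsilyloxy)heptan-2-yl]oxy}phenyl]-2-diazoethan-1-one, via acid chloride 11 (not isolated)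
Conditions: 1-chloro-N,N,2-trimethylprop-1-en-1-amine, CH2Cl2, 0 °C to rt; then CH2N2, Et3N, Et2O/THF, 0 °C
Reagents that add atoms: diazomethane, C=[N+]=[N-]
Why: The Ghosez chloroenamine forms the acid chloride under neutral conditions (no HCl to threaten the tertiary triethylsilyl ether), and acylation of diazomethane, the first stage of the Arndt–Eistert sequence, then gives the diazo ketone while Et3N takes up the HCl so that no chloromethyl ketone forms.

**Step 8**
Reactants: 12 1-[4-bromo-5-(tert-butyldimethylsilyloxy)-2-{[(2R)-6-methyl-6-(triethylsilyloxy)heptan-2-yl]oxy}phenyl]-2-diazoethan-1-one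
Product: 13 (2R)-7-bromo-6-(tert-butyldimethylsilyloxy)-2-methyl-2-[4-methyl-4-(triethylsilyloxy)pentyl]chroman-4-one
Conditions: Rh2(OAc)4 (2 mol%), CH2Cl2, 40 °C, slow addition of 12 by syringe pump, 4 Å MS
Reagents that add atoms: none
Why: Rh2(OAc)4, a divalent rhodium dimer, takes N2 from the diazo carbon of 12 to give an electrophilic ketocarbenoid at C3, which inserts through a concerted three-centre transition state with hydride-transfer character into the methine C2–H bond of the ortho sec-alkoxy group. The closest known reaction type is the dirhodium carboxylate-catalysed intramolecular C–H insertion of ortho-alkoxyaryl diazo ketones to chroman-4-ones, combined with the general retention of configuration when carbenoids insert into stereogenic methine C–H bonds. The pyranone ring closes in a 1,6-insertion mode by formation of the C2–C3 bond, the usually preferred 1,5-mode being unavailable because the fifth atom from the carbenoid carbon is O1. The new quaternary stereocentre C2 is controlled by the existing ether stereocentre alone: C3 enters on the face from which hydrogen leaves, so (R)-12 should give (R)-13 without a chiral ligand. The step needs chemoselectivity for C–H insertion over attack of the O1 lone pair (oxonium ylide, then 1,2-shift to a benzofuran-3-one) and over carbenoid dimerisation; the first rests on the low basicity of O1, which is conjugated with the aryl ketone and carries a branched alkyl group with no easy allyl- or benzyl-type shift so that ylide formation can revert, and on the high hydridic character of a tertiary C–H bond α to oxygen, while the second is handled by slow addition at high dilution. No other C–H bond competes, since chain carbons beyond C2 would need a ring of seven or more and the tertiary silyl ether carbon carries no hydrogen.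

**Step 9**
Reactants: 13 (2R)-7-bromo-6-(tert-butyldimethylsilyloxy)-2-methyl-2-[4-methyl-4-(triethylsilyloxy)pentyl]chroman-4-one
Product: 14 (2R)-7-bromo-6-hydroxy-2-(4-hydroxy-4-methylpentyl)-2-methylchroman-4-one
Conditions: Bu4NF, AcOH, THF, 0 °C to rt
Reagents that add atoms: none
Why: Fluoride-mediated desilylation, driven by the strong Si–F bond, should remove the aryl and the tertiary silyl ether in one operation, and the acetic acid buffer keeps the medium from becoming basic enough to open the chromanone by retro-oxa-Michael reaction, which would racemise C2.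

**Compound list**

1 | 4-bromo-2,5-dimethoxybenzaldehyde | COc1cc(C=O)c(OC)cc1Br | starting material
2 | 4-bromo-2,5-dihydroxybenzaldehyde | Oc1cc(C=O)c(O)cc1Br | intermediate
3 | 4-bromo-5-(tert-butyldimethylsilyloxy)-2-hydroxybenzaldehyde | CC(C)(C)[Si](C)(C)Oc1cc(C=O)c(O)cc1Br | intermediate
4 | 4-bromo-2-methylbutan-2-ol | CC(C)(O)CCBr | starting material
5 | [(4-bromo-2-methylbutan-2-yl)oxy]triethylsilane | CC[Si](CC)(CC)OC(C)(C)CCBr | intermediate
6 | (S)-2-methyloxirane | C[C@H]1CO1 | starting material
7 | [3-methyl-3-(triethylsilyloxy)butyl]magnesium bromide | CC[Si](CC)(CC)OC(C)(C)CC[Mg]Br | intermediate (not isolated)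
8 | (2S)-6-methyl-6-(triethylsilyloxy)heptan-2-ol | CC[Si](CC)(CC)OC(C)(C)CCC[C@H](C)O | intermediate
9 | 4-bromo-5-(tert-butyldimethylsilyloxy)-2-{[(2R)-6-methyl-6-(triethylsilyloxy)heptan-2-yl]oxy}benzaldehyde | CC[Si](CC)(CC)OC(C)(C)CCC[C@@H](C)Oc1cc(Br)c(O[Si](C)(C)C(C)(C)C)cc1C=O | intermediate
10 | 4-bromo-5-(tert-butyldimethylsilyloxy)-2-{[(2R)-6-methyl-6-(triethylsilyloxy)heptan-2-yl]oxy}benzoic acid | CC[Si](CC)(CC)OC(C)(C)CCC[C@@H](C)Oc1cc(Br)c(O[Si](C)(C)C(C)(C)C)cc1C(=O)O | intermediate
11 | 4-bromo-5-(tert-butyldimethylsilyloxy)-2-{[(2R)-6-methyl-6-(triethylsilyloxy)heptan-2-yl]oxy}benzoyl chloride | CC[Si](CC)(CC)OC(C)(C)CCC[C@@H](C)Oc1cc(Br)c(O[Si](C)(C)C(C)(C)C)cc1C(=O)Cl | intermediate (not isolated)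
12 | 1-[4-bromo-5-(tert-butyldimethylsilyloxy)-2-{[(2R)-6-methyl-6-(triethylsilyloxy)heptan-2-yl]oxy}phenyl]-2-diazoethan-1-one | CC[Si](CC)(CC)OC(C)(C)CCC[C@@H](C)Oc1cc(Br)c(O[Si](C)(C)C(C)(C)C)cc1C(=O)C=[N+]=[N-] | intermediate
13 | (2R)-7-bromo-6-(tert-butyldimethylsilyloxy)-2-methyl-2-[4-methyl-4-(triethylsilyloxy)pentyl]chroman-4-one | CC[Si](CC)(CC)OC(C)(C)CCC[C@]1(C)CC(=O)c2cc(O[Si](C)(C)C(C)(C)C)c(Br)cc2O1 | intermediate
14 | (2R)-7-bromo-6-hydroxy-2-(4-hydroxy-4-methylpentyl)-2-methylchroman-4-one | CC(C)(O)CCC[C@]1(C)CC(=O)c2cc(O)c(Br)cc2O1 | target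

**Step count**

Total: 9 steps. Longest linear sequence: 7 steps (1 → 2 → 3 → 9 → 10 → 12 → 13 → 14, or equally 4 → 5 → 8 → 9 → 10 → 12 → 13 → 14).

**Steps most likely to fail**

Step 8. The carbenoid may be captured by the O1 lone pair, and the oxonium ylide may then undergo a 1,2-shift of the sec-alkyl group with contraction to a five-membered ring. The carbenoid may also dimerise. If the insertion turns stepwise (hydride transfer, then collapse of an ion pair), some configurational purity at C2 may be lost. The fallback gives up the insertion for a Kabbe condensation with resolution; it sets out from 3 and 8 and returns at 13. Addition of MeMgBr (2.2 equiv, THF, −78 to 0 °C) to 3 should give racemic 4-bromo-5-(tert-butyldimethylsilyloxy)-2-(1-hydroxyethyl)phenol F1, and MnO2 in CH2Cl2 should oxidise the benzylic alcohol to 1-[4-bromo-5-(tert-butyldimethylsilyloxy)-2-hydroxyphenyl]ethan-1-one F2. Dess–Martin oxidation of 8 should give 6-methyl-6-(triethylsilyloxy)heptan-2-one F3. Condensation of F2 with F3 under pyrrolidine in MeCN at 60 °C (no alcohol, to spare the aryl silyl ether) should give racemic 7-bromo-6-(tert-butyldimethylsilyloxy)-2-methyl-2-[4-methyl-4-(triethylsilyloxy)pentyl]chroman-4-one F4 by aldol-type condensation and oxa-Michael closure. Preparative HPLC on a chiral stationary phase would then deliver 13; the racemate also serves as the reference for checking the enantiomeric purity of material from step 8.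

Step 5. The hindered, hydrogen-bonded phenol may be a sluggish pronucleophile, so that the alkoxyphosphonium ion is lost by elimination to alkenes or by attack of the hydrazide nitrogen. The fallback replaces the redox condensation by a Williamson etherification of a preformed sulfonate; it sets out from 8 and 3 and returns at 9. Mesylation of 8 (MsCl, Et3N, CH2Cl2, 0 °C) should give (2S)-6-methyl-6-(triethylsilyloxy)heptan-2-yl methanesulfonate F5, with the configuration untouched. Reaction of F5 with 3 and dry K2CO3 in MeCN at 60 °C should give 9 by SN2 displacement with inversion.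

Step 7. Adventitious HCl may cleave the tertiary silyl ether or add to the diazo ketone to give a chloromethyl ketone, and the hindered ortho-alkoxybenzoyl chloride may acylate diazomethane slowly. The fallback builds the diazo group by diazo transfer to a methyl ketone and bypasses 10 and 11; it sets out from 9 and returns at 12. Addition of MeMgBr to 9 (THF, −78 °C) should give 1-[4-bromo-5-(tert-butyldimethylsilyloxy)-2-{[(2R)-6-methyl-6-(triethylsilyloxy)heptan-2-yl]oxy}phenyl]ethan-1-ol F6 as a mixture of carbinol epimers. Dess–Martin oxidation should give 1-[4-bromo-5-(tert-butyldimethylsilyloxy)-2-{[(2R)-6-methyl-6-(triethylsilyloxy)heptan-2-yl]oxy}phenyl]ethan-1-one F7. Claisen trifluoroacetylation (LiN(SiMe3)2, CF3CO2CH2CF3, THF, −78 °C) should give 1-[4-bromo-5-(tert-butyldimethylsilyloxy)-2-{[(2R)-6-methyl-6-(triethylsilyloxy)heptan-2-yl]oxy}phenyl]-4,4,4-trifluorobutane-1,3-dione F8. Detrifluoroacetylative diazo transfer (MsN3, Et3N, H2O, MeCN, rt; Danheiser procedure) should then give 12.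

**Further compounds**

F1 | step 8 | 4-bromo-5-(tert-butyldimethylsilyloxy)-2-(1-hydroxyethyl)phenol (racemic) | CC(O)c1cc(O[Si](C)(C)C(C)(C)C)c(Br)cc1O
F2 | step 8 | 1-[4-bromo-5-(tert-butyldimethylsilyloxy)-2-hydroxyphenyl]ethan-1-one | CC(=O)c1cc(O[Si](C)(C)C(C)(C)C)c(Br)cc1O
F3 | step 8 | 6-methyl-6-(triethylsilyloxy)heptan-2-one | CC(=O)CCCC(C)(C)O[Si](CC)(CC)CC
F4 | step 8 | racemic 7-bromo-6-(tert-butyldimethylsilyloxy)-2-methyl-2-[4-methyl-4-(triethylsilyloxy)pentyl]chroman-4-one | CC[Si](CC)(CC)OC(C)(C)CCCC1(C)CC(=O)c2cc(O[Si](C)(C)C(C)(C)C)c(Br)cc2O1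
F5 | step 5 | (2S)-6-methyl-6-(triethylsilyloxy)heptan-2-yl methanesulfonate | CC[Si](CC)(CC)OC(C)(C)CCC[C@H](C)OS(C)(=O)=O
F6 | step 7 | 1-[4-bromo-5-(tert-butyldimethylsilyloxy)-2-{[(2R)-6-methyl-6-(triethylsilyloxy)heptan-2-yl]oxy}phenyl]ethan-1-ol (carbinol epimers) | CC[Si](CC)(CC)OC(C)(C)CCC[C@@H](C)Oc1cc(Br)c(O[Si](C)(C)C(C)(C)C)cc1C(C)O
F7 | step 7 | 1-[4-bromo-5-(tert-butyldimethylsilyloxy)-2-{[(2R)-6-methyl-6-(triethylsilyloxy)heptan-2-yl]oxy}phenyl]ethan-1-one | CC[Si](CC)(CC)OC(C)(C)CCC[C@@H](C)Oc1cc(Br)c(O[Si](C)(C)C(C)(C)C)cc1C(C)=O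
F8 | step 7 | 1-[4-bromo-5-(tert-butyldimethylsilyloxy)-2-{[(2R)-6-methyl-6-(triethylsilyloxy)heptan-2-yl]oxy}phenyl]-4,4,4-trifluorobutane-1,3-dione | CC[Si](CC)(CC)OC(C)(C)CCC[C@@H](C)Oc1cc(Br)c(O[Si](C)(C)C(C)(C)C)cc1C(=O)CC(=O)C(F)(F)F
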